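(The numbers in the tables come from a simulation for an exercise, noise included.)

One run cannot say whether conversion or time lowers a product's excess, since the two grow together in it; compare runs at one time.

| flask | left-handed substrate | right-handed substrate | partner | remark | time |
|---|---|---|---|---|---|
| ochre | 5 mM | 5 mM | 30 mM | run made earlier |  |
| amber | 7.5 mM | 7.5 mM | 30 mM | run made earlier |  |
| blue | 10 mM | 10 mM | 60 mM | run made earlier |  |
| flask | 10 mM | 10 mM | 30.0 mM |  | 3.0 d |

| run | time / d | left-handed product / % | right-handed product / % |
|---|---|---|---|
| ochre | 0.250 | 2.4 | 2.2 |
| ochre | 0.625 | 4.7 | 1.9 |
| ochre | 1.25 | 7.7 | 2.9 |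
| ochre | 2.08 | 11.6 | 4.6 |
| ochre | 3.00 | 14.7 | 4.3 |
| ochre | 4.00 | 18.2 | 9.5 |
| amber | 0.250 | 0.3 | 0 |
| amber | 0.500 | 3.8 | 2.0 |
| amber | 0.833 | 6.5 | 1.3 |
| amber | 1.25 | 9.0 | 3.0 |
| amber | 2.00 | 13.3 | 3.4 |
| amber | 4.00 | 17.5 | 8.5 |
| blue | 0.625 | 9.2 | 2.2 |
| blue | 1.25 | 16.5 | 3.7 |
| blue | 2.00 | 20.4 | 6.7 |
| blue | 3.00 | 25.8 | 11.4 |
| blue | 4.00 | 30.9 | 14.1 |

(standard deviation of a reading: 1 percentage point)

1. left-handed product and right-handed product together, in percent of the left-handed substrate and right-handed substrate charged together, at 3.0 d
2. excess of left-handed product over right-handed product in the product at 3.0 d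
3. whether the exchange between left-handed substrate and right-handed substrate keeps pace with the reaction: how far the product's excess at 3.0 d gets from its value without exchange to its value with instant exchange (above 80% keeps pace, below 20% hardly takes part, else lags behind)

- partner is single-handed; left-handed substrate and right-handed substrate are mirror images of each other, charged as a racemate, each of them at the stated concentration
- the numbers in the tables scatter by 1 percentage point (one standard deviation)
- an excess is the difference of the two amounts in percent of their sum
- an excess is below zero if the other one leads
- the handed part of partner does not stay in what it makes, so the products of the two hands are mirror images too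

Keep the books in fractions of the charge. By charge, substrate is the limiting reagent: the two hands hold 20.0 mM, less than the 30.0 mM of partner.

Open one account per hand and assume no exchange, so each half loses what its own product gains. The fraction left of the left half is then f_L = 1 − 2P, and f_R follows likewise from the right-handed product. If products also stay as made, both halves run on one clock and ln f_L / ln f_R holds still.

Enter ochre at 4.00 d: f_L is 63.6% and f_R is 81.0%, which gives 2.15. This is the selectivity factor on the fraction left, a reading with its scatter.

Apply it to blue at 4.00 d, which has run further. Its f_L of 38.2% books a right-handed product of 18.1% and an excess of 26.2%. Blue reads 37.3%, higher than the no-exchange book. So commit to exchange taking part; how closely it keeps pace stays open here, since no instant-exchange value has been reckoned.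

Close the books for the flask on ochre, which has the same partner charge: 19.0% product at 3.00 d, the other 81.0% outside the products.

The forecast gives 20%, 46% and hardly takes part, differing from this reckoning on pace: “The left product also follows simple depletion of its own half, so exchange hardly takes part.”

The flask gives 20.9% with excess 43.8%, and exchange keeps pace, 95% of the way. At 3.00 d the flask keeps 45% of its left-handed substrate and 45% of its right-handed substrate, the two hands nearly level. Applied to the flask's left-handed product, 2.15 books an excess of 32.4%, below the flask's; the computed no-exchange value is 37.8%.

    partner + left-handed substrate → left-handed product (k = 0.500 /M/h)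
    partner + right-handed substrate → right-handed product (k = 0.0860 /M/h)
    left-handed substrate ⇌ achiral form (K = 1.50, k = 0.720 /h)
    right-handed substrate ⇌ achiral form (K = 1.50, k = 0.720 /h)
    partner ⇌ dormant form (K = 0.980, k = 0.0150 /h)
    left-handed product ⇌ right-handed product (k = 0.00600 /h)

With 120 mM of partner, 2.15 books 30.0% right-handed product and an excess of 17.8%. That flask computes 17.9% and 41.3%.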